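(All constants are made up; what happens was integrated by code.)

Per loaded enzyme in the charged flask, the way on to target ran at 374 s⁻¹ and the way to spent catalyst at 0.0900 s⁻¹, far slower, and the ratio of these two is what I carried through.

    starting material + free enzyme ⇌ first complex (K1 = 23 L mol⁻¹, k1 = 7.7 × 10⁵ L mol⁻¹ s⁻¹)
    second complex → free enzyme + target (k2 = 390 s⁻¹)
    free enzyme + added ligand ⇌ idle complex, settled at all times (K3 = 1.3 × 10⁵ L mol⁻¹)
    second substrate + loaded enzyme ⇌ second complex (K4 = 9.6 L mol⁻¹, k4 = 5.5 × 10⁵ L mol⁻¹ s⁻¹)
    starting material + loaded enzyme → spent catalyst (k5 = 1.8 L mol⁻¹ s⁻¹)
    first complex ⇌ loaded enzyme + first product (K6 = 0.045 M, k6 = 10000 s⁻¹)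

starting material 0.050 M; second substrate 0.100 M; free enzyme 5.0 µM; added ligand 7.4 µM

- the form that holds most of the catalyst when 20 % of the starting material are converted (second complex / spent catalyst / idle complex / free enzyme / loaded enzyme / first complex)
- its share of the catalyst then
- factor on the rate of making target when 20 % of the starting material are converted if second substrate is charged twice over
- factor on the rate when 20 % of the starting material are converted if free enzyme is charged at 25 µM instead

- percentages count the starting material that a species holds: one spent catalyst counts as two
- charge of starting material (flask): 0.050 M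

Second complex fell back at 57300 s⁻¹, faster than it went on at 390 s⁻¹, so I held it at balance with loaded enzyme. Target then came at 390 s⁻¹ × 9.6 L mol⁻¹ × c(second substrate) × c(loaded enzyme), and spent catalyst at 1.8 L mol⁻¹ s⁻¹ × c(starting material) × c(loaded enzyme). Dividing one by the other removes c(loaded enzyme):

1.8 L mol⁻¹ s⁻¹ × c(starting material) / (390 s⁻¹ × 9.6 L mol⁻¹ × c(second substrate)) = 2.40 × 10⁻⁴ at the charge

This is the kill chance per turnover, the inverse of the partition ratio. I took both reagents as losing about 0.0100 M by the conversion asked, and since the charge of starting material was smaller, the chance could only fall on the way, to 2.14 × 10⁻⁴. That gave me a bracket on spent catalyst in this flask: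

from above: 2.40 × 10⁻⁴ × 0.0100 M = 2.40 µM, or 48.1 % of the catalyst

from below: 2.14 × 10⁻⁴ × 0.0100 M = 2.14 µM, or 42.7 % of the catalyst

The chance fell nearly evenly with conversion, so I tightened the bracket to its middle, 45.4 %. In this flask loaded enzyme could hold at most 30.7 %, less than the lower bound, and at balance second complex stood below loaded enzyme. With idle complex and first complex taken at balance with free enzyme, and added ligand as charged, free enzyme could hold at most 19.9 %, again less than the lower bound, and each of those two complexes stood below free enzyme, so I chose spent catalyst. The two rate factors I did not reckon by hand.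

The forecast named spent catalyst at 46 %, inside my bracket and a little above my middle, "more than any active form", with factors 2.15 and 8.6.

After 18.3 s this flask held spent catalyst at 45.8 %, beside loaded enzyme at 20.3 % and second complex at 17.4 %, and the factors came out at 2.15 and 8.57. The forecast held.

At that conversion in this flask, the way on to target stood at about 337 s⁻¹ per loaded enzyme against 0.0720 s⁻¹ for the way to spent catalyst, a kill chance of 2.14 × 10⁻⁴, which is 11.1 % below its charged value. The chance holds no catalyst concentration, so for the flask charged with 25 µM of free enzyme the same two chances give between 8.55 % and 9.62 %, and that flask showed spent catalyst at 9.14 %.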